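Slowness shows first in both earlier runs: after 0.833 h, complex with three exchanged stands at 0.2% in the delta run and at 0.1% in the epsilon run.

the same everywhere: gas 200 mM (held)
- delta: starting complex 0.20 M; run made earlier
- epsilon: starting complex 0.91 M; run made earlier
- Thursday's: starting complex 1.5 M; time 10 h
- Monday's: starting complex 0.25 M; time 10 h
- Friday's: starting complex 0.30 M; time 10 h
- Sunday's: starting complex 3.0 M; time 10 h
- Tuesday's: starting complex 0.95 M; time 10 h

| run | time / h | complex with three exchanged / % |
|---|---|---|
| delta | 0.417 | 0.1 |
| delta | 0.833 | 0.2 |
| delta | 1.33 | 1.9 |
| delta | 2.50 | 13.6 |
| delta | 5.00 | 46.9 |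
| epsilon | 0.417 | 0 |
| epsilon | 0.833 | 0.1 |
| epsilon | 1.33 | 0 |
| epsilon | 2.50 | 0.3 |
| epsilon | 5.00 | 2.9 |

(readings scatter by 0.3 percentage points)

- leaving ligand is meant together with its crystals
- solid, in amounts per volume of the solution: crystals
- at the start none of incoming ligand is dissolved
- the numbers in the tables scatter by 0.3 percentage points (one standard deviation)
- steps thought possible: starting complex + incoming ligand <-> leaving ligand + complex with one exchanged; complex with one exchanged + incoming ligand <-> leaving ligand + complex with two exchanged; complex with two exchanged + incoming ligand <-> leaving ligand + complex with three exchanged; gas <-> incoming ligand; crystals <-> leaving ligand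

1. ranking by amount of complex with three exchanged, in percent of the starting complex charged, from high to low, at 10 h (Thursday's / Monday's / Friday's / Sunday's / Tuesday's)
2. the amount of complex with three exchanged, in percent of the starting complex charged of the flask you put first, at 10 h
3. the amount of complex with three exchanged, in percent of the starting complex charged of the flask you put last, at 10 h

Two numbers seem not to go together. The epsilon run holds 4.55 times the charge of the delta run, yet at 5.00 h its complex with three exchanged, counted per volume, is 3.55 times smaller.

No incoming ligand is dissolved at the start, and all of it has to come from the gas, which is held equal in both runs. The reckoning here therefore takes uptake of gas as the rate-limiting step, with one supply shared over the whole charge. With 1.60 for Monday's at 10 h, the share of each complex is then taken to follow the dose, the hours of uptake divided by the charge, as a multiple of the same ratio for the delta run at 5.00 h.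

As a test, the delta run at 1.33 h has a dose of 0.266 and reads 1.9%, while the epsilon run at 5.00 h has 0.220 and reads 2.9%. This pair stands the wrong way round, since the epsilon run has the smaller dose and reads more, so the dose doesn't rank these two readings from different times. Read at one time, at 5.00 h, the delta run has the larger dose and reads more. The dose is therefore used here to rank flasks read at one time, and brackets from other times are rough.

At 10 h the doses are 1.60 for Monday's, 1.33 for Friday's, 0.421 for Tuesday's, 0.267 for Thursday's and 0.133 for Sunday's. As a rough bracket, Monday's lies above the delta run's 46.9%, and Sunday's lies between the epsilon readings 0.3% and 2.9%, whose doses are 0.110 and 0.220.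

The forecast gives Monday's > Friday's > Tuesday's > Thursday's > Sunday's, with 79% and 0.8%, on the ground that “gas dissolution limits the supply”.

The flasks give Monday's > Friday's > Tuesday's > Thursday's > Sunday's, with 75.8% for Monday's and 0.638% for Sunday's.

    starting complex + incoming ligand ⇌ leaving ligand + complex with one exchanged (K = 10.0, k = 0.0110 M⁻¹ s⁻¹)
    complex with one exchanged + incoming ligand ⇌ leaving ligand + complex with two exchanged (K = 3.90, k = 0.00130 M⁻¹ s⁻¹)
    complex with two exchanged + incoming ligand ⇌ leaving ligand + complex with three exchanged (K = 2.00, k = 0.0700 M⁻¹ s⁻¹)
    gas ⇌ incoming ligand, rate k4*(csat - [incoming ligand]) (kL = 2.10 × 10⁻⁴ s⁻¹)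
    crystals ⇌ leaving ligand, rate k5*(cs5 - [leaving ligand]) while solid is left; crystals form when [leaving ligand] > cs5 (solubility = 0.0810 M, k = 0.00680 s⁻¹)

Both figures fall where the dose placed them, and the order of the flasks is the order of their doses. The neighbouring flask is Monday's read at 4.0 h, with a dose of 0.640. That lies between the delta run's 0.500 and 1.00, so the same rough reckoning brackets its complex with three exchanged between 13.6% and 46.9%. It reads 26.3%, and the largest share in that flask is complex with one exchanged, at 51.3%.

The numbers in the tables were generated by integration for an exercise; noise was put on by code.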